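The cyclopentane C1–C5 carries the C4 carbinol next to C5–C6(O), an aldol pattern. Opened there, it is a keto-aldehyde, that is, an ozonised cyclohexene C4=C6. Its bonds C2–C3 and C5–C1 are made together by a catalytic enantioselective, para-selective Diels–Alder reaction of two achiral acyclic olefins, 2-isopropylbutadiene and 2-allylacrolein, which sets quaternary C1. The formyl group, the latent C15 methyl, then relays C5 and C4 through a cis-fused lactol. C6 follows by chelation, C8/C9 by directed epoxidation after ring-closing metathesis. Daucane numbering is used: C1 quaternary ring-fusion carbon, C4 carbinol, C5 ring-fusion CH, C6 ester carbon, C8/C9 epoxide, C15 methyl on C1.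

Key step: step 3

Remark: β denotes the face of the C15 methyl group on C1, α the opposite face; atom numbers in the Why lines are target (daucane) numbers.

Assumption: the (R)-diphenylprolinol-derived oxazaborolidinium catalyst is taken to expose the face of 4 that leads to (S)-5; if the facial sense is the reverse, the mirror-image catalyst from (S)-diphenylprolinol is used with no other change.

**Route**

Step 1
Reactants: 1 3-methylbut-1-yne
Product: 2 2-(propan-2-yl)buta-1,3-diene
Conditions: ethene (4 bar), second-generation Grubbs catalyst (3 mol %), CH2Cl2, 40 °C, sealed vessel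
Reagents that add atoms: ethene, C=C
Why: Cross enyne metathesis of a terminal alkyne with ethene places a methylidene unit on each alkyne carbon and should give the 2-substituted 1,3-diene directly; no stereocentre is formed.

Step 2
Reactants: 3 pent-4-enal
Product: 4 2-methylidenepent-4-enal (2-allylacrolein)
Conditions: 37 % aq. CH2O, pyrrolidine (10 mol %), propanoic acid (10 mol %), iPrOH, 45 °C
Reagents that add atoms: formaldehyde, C=O
Why: Amine-catalysed Mannich condensation with formaldehyde followed by elimination of the amine (α-methylenation of an aldehyde) should give the 2-substituted acrolein; no stereocentre is formed.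

Step 3
Reactants: 2 2-(propan-2-yl)buta-1,3-diene; 4 2-methylidenepent-4-enal
Product: 5 (1S)-4-(propan-2-yl)-1-(prop-2-en-1-yl)cyclohex-3-ene-1-carbaldehyde
Conditions: chiral oxazaborolidinium triflimide from (R)-α,α-diphenylprolinol, o-tolylboronic acid and HNTf2 (10 mol %), CH2Cl2, −78 → −40 °C
Reagents that add atoms: none
Why: The cationic boron Lewis acid binds the formyl oxygen of 4 and lowers its LUMO, and diene 2 adds in a concerted, asynchronous [4+2] cycloaddition in which the enal CH2 bonds to the diene CH2 next to the isopropyl-bearing carbon (C2–C3) and the formyl-bearing carbon bonds to the other diene CH2 (C5–C1). The closest known reaction type is the enantioselective Diels–Alder reaction of 2-substituted acroleins with 2-substituted butadienes under chiral oxazaborolidinium catalysis. One ring, the cyclohexene, is closed by intermolecular [4+2] cycloaddition, both new σ-bonds forming suprafacially on each partner. The single new stereocentre, quaternary C1, is controlled by the catalyst, whose aryl group shields one face of the bound s-trans enal. The step needs para regioselectivity, which is secured by the match of the larger diene HOMO coefficient (CH2 next to the alkyl-bearing carbon) with the larger enal LUMO coefficient (β-CH2) and is reinforced by Lewis acid activation, and it needs chemoselectivity for the conjugated alkene, which is secured because the isolated allyl double bond is not activated.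

Step 4
Reactants: 5 (1S)-4-(propan-2-yl)-1-(prop-2-en-1-yl)cyclohex-3-ene-1-carbaldehyde
Product: 6 [(1S)-4-(propan-2-yl)-1-(prop-2-en-1-yl)cyclohex-3-en-1-yl]methanol
Conditions: NaBH4, MeOH, 0 °C
Reagents that add atoms: none
Why: Hydride reduction of the neopentyl aldehyde with NaBH4 is expected to leave both alkenes and the quaternary stereocentre untouched.

Step 5
Reactants: 6 [(1S)-4-(propan-2-yl)-1-(prop-2-en-1-yl)cyclohex-3-en-1-yl]methanol
Product: 9 1-[(3S)-5-hydroxy-3-(prop-2-en-1-yl)oxolan-3-yl]-4-methylpentan-3-one (lactol as anomeric mixture), via ozonide 7 (not isolated), via keto-aldehyde 8 (not isolated)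
Conditions: O3 (ca. 1 equiv, Sudan Red 7B end point), CH2Cl2, −78 °C; then PPh3, −78 °C → rt
Reagents that add atoms: ozone, [O-][O+]=O
Why: Ozonolysis with reductive work-up: the electron-rich trisubstituted ring alkene should react with electrophilic ozone well before the monosubstituted allyl group when ozone is limited by the indicator, and the liberated aldehyde is captured by the neighbouring CH2OH as a five-membered lactol; no defined stereocentre is created.

Step 6
Reactants: 9 1-[(3S)-5-hydroxy-3-(prop-2-en-1-yl)oxolan-3-yl]-4-methylpentan-3-one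
Product: 11 (3aS,6R,6aR)-6-(propan-2-yl)-3a-(prop-2-en-1-yl)hexahydro-1H-cyclopenta[c]furan-1,6-diol (anomeric mixture at C1 of the bicycle), via hydroxy-aldehyde 10 (not isolated)
Conditions: pyrrolidine (30 mol %), AcOH (30 mol %), THF, 23 °C
Reagents that add atoms: none
Why: Aldehyde-selective enamine formation from the masked aldehyde of the lactol (the isopropyl ketone is too hindered) should trigger a 5-enolexo intramolecular aldol addition to the ketone; C5 stays epimerisable through the enamine and is drained into the only epimer able to close the cis-fused lactol (formyl cis to CH2OH), while at C4 the isopropyl group takes the convex face so that the hydroxyl is cis to the lactol carbon, and lactol closure removes the free aldehyde needed for dehydration.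

Step 7
Reactants: 11 (3aS,6R,6aR)-6-(propan-2-yl)-3a-(prop-2-en-1-yl)hexahydro-1H-cyclopenta[c]furan-1,6-diol
Product: 13 (1R,2S,3S)-3-(hydroxymethyl)-2-[(1S)-1-hydroxy-3-methylbut-3-en-1-yl]-1-(propan-2-yl)-3-(prop-2-en-1-yl)cyclopentan-1-ol, via bis(chloromagnesium) alkoxide 12 (not isolated)
Conditions: 2-methylallylmagnesium chloride (4 equiv), THF, −78 → 0 °C; aq. NH4Cl
Reagents that add atoms: 2-methylallylmagnesium chloride, CC(=C)C[Mg]Cl
Why: Two equivalents of the Grignard reagent deprotonate both hydroxyls of the lactol, whose anomeric alkoxide opens to the aldehyde dialkoxide 12, in which the C4 alkoxide and the C6 carbonyl should be held in a six-membered magnesium chelate (Cram-chelate model) cis-fused to the cyclopentane, so that Grignard addition to the carbonyl face opposite C1 sets (6S), that is, the 6α-alcohol.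

Step 8
Reactants: 13 (1R,2S,3S)-3-(hydroxymethyl)-2-[(1S)-1-hydroxy-3-methylbut-3-en-1-yl]-1-(propan-2-yl)-3-(prop-2-en-1-yl)cyclopentan-1-ol
Product: 14 (3R,3aS,4S,8aS)-8a-(hydroxymethyl)-6-methyl-3-(propan-2-yl)-1,2,3,3a,4,5,8,8a-octahydroazulene-3,4-diol
Conditions: second-generation Grubbs catalyst (5 mol %), CH2Cl2 (5 mM), 40 °C
Reagents that add atoms: none
Why: Ring-closing metathesis between the monosubstituted and the 1,1-disubstituted alkene should close the seven-membered ring with the trisubstituted C8=C9 alkene, the trans ring fusion being already fixed at C1 and C5.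

Step 9
Reactants: 14 (3R,3aS,4S,8aS)-8a-(hydroxymethyl)-6-methyl-3-(propan-2-yl)-1,2,3,3a,4,5,8,8a-octahydroazulene-3,4-diol
Product: 15 O-{[(3R,3aS,4S,8aS)-3,4-dihydroxy-6-methyl-3-(propan-2-yl)-2,3,3a,4,5,8-hexahydroazulen-8a(1H)-yl]methyl} O-phenyl carbonothioate
Conditions: PhOC(S)Cl (1.1 equiv), pyridine, CH2Cl2, 0 °C
Reagents that add atoms: O-phenyl chlorothionoformate, S=C(Cl)Oc1ccccc1
Why: Thionocarbonate formation (first stage of a Barton–McCombie deoxygenation) should occur at the primary hydroxyl, the secondary one being flanked by the ring fusion and the tertiary one being unreactive.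

Step 10
Reactants: 15 O-{[(3R,3aS,4S,8aS)-3,4-dihydroxy-6-methyl-3-(propan-2-yl)-2,3,3a,4,5,8-hexahydroazulen-8a(1H)-yl]methyl} O-phenyl carbonothioate
Product: 16 (3R,3aS,4S,8aR)-6,8a-dimethyl-3-(propan-2-yl)-1,2,3,3a,4,5,8,8a-octahydroazulene-3,4-diol (dauc-8-ene-4β,6α-diol)
Conditions: Bu3SnH, AIBN (cat.), toluene, 110 °C
Reagents that add atoms: none
Why: Barton–McCombie radical deoxygenation: the tributyltin radical adds to the C=S group, the primary C–O bond fragments at 110 °C and the neopentyl-type radical, which has no productive cyclisation mode, is reduced by Bu3SnH to the C15 methyl group without touching a stereocentre.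

Step 11
Reactants: 16 (3R,3aS,4S,8aR)-6,8a-dimethyl-3-(propan-2-yl)-1,2,3,3a,4,5,8,8a-octahydroazulene-3,4-diol
Product: 17 (1R,4R,5S,6S,8R,9S)-8,9-epoxydaucane-4,6-diol (8α,9α-epoxide of 16)
Conditions: VO(acac)2 (5 mol %), tBuOOH, CH2Cl2, 0 °C → rt
Reagents that add atoms: tert-butyl hydroperoxide, CC(C)(C)OO
Why: Vanadium-catalysed hydroxyl-directed epoxidation: the homoallylic C6 hydroxyl on the α-face should deliver the peroxide oxygen to the α-face of C8=C9, which is also the face remote from the β C15 methyl, setting (8R,9S).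

Step 12
Reactants: 17 (1R,4R,5S,6S,8R,9S)-8,9-epoxydaucane-4,6-diol
Product: 18 (1R,4R,5S,6S,8R,9S)-8,9-epoxy-4-hydroxydaucan-6-yl 4-methoxybenzoate (CNP0235939.1)
Conditions: 4-MeOC6H4COCl, Et3N, DMAP (cat.), CH2Cl2, 0 °C → rt
Reagents that add atoms: 4-methoxybenzoyl chloride, COc1ccc(cc1)C(Cl)=O
Why: DMAP-catalysed acylation should esterify only the secondary C6 hydroxyl, the tertiary C4 hydroxyl being too hindered, and the basic medium preserves the epoxide.

**Compound list**

1 | 3-methylbut-1-yne | CC(C)C#C | starting material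
2 | 2-(propan-2-yl)buta-1,3-diene | C=CC(=C)C(C)C | intermediate
3 | pent-4-enal | C=CCCC=O | starting material
4 | 2-methylidenepent-4-enal | C=CCC(=C)C=O | intermediate
5 | (1S)-4-(propan-2-yl)-1-(prop-2-en-1-yl)cyclohex-3-ene-1-carbaldehyde | O=C[C@]1(CC=C)CCC(C(C)C)=CC1 | intermediate
6 | [(1S)-4-(propan-2-yl)-1-(prop-2-en-1-yl)cyclohex-3-en-1-yl]methanol | OC[C@]1(CC=C)CCC(C(C)C)=CC1 | intermediate
7 | ozonide (1,2,4-trioxolane) of the ring alkene of 6 | OC[C@]1(CC=C)CCC2(C(C)C)OOC(C1)O2 | intermediate (not isolated)
8 | (3S)-3-(hydroxymethyl)-7-methyl-6-oxo-3-(prop-2-en-1-yl)octanal | OC[C@@](CC=C)(CC=O)CCC(=O)C(C)C | intermediate (not isolated)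
9 | 1-[(3S)-5-hydroxy-3-(prop-2-en-1-yl)oxolan-3-yl]-4-methylpentan-3-one | OC1C[C@@](CC=C)(CCC(=O)C(C)C)CO1 | intermediate
10 | (1R,2R,5S)-2-hydroxy-5-(hydroxymethyl)-2-(propan-2-yl)-5-(prop-2-en-1-yl)cyclopentane-1-carbaldehyde | OC[C@]1(CC=C)CC[C@@](O)(C(C)C)[C@@H]1C=O | intermediate (not isolated)
11 | (3aS,6R,6aR)-6-(propan-2-yl)-3a-(prop-2-en-1-yl)hexahydro-1H-cyclopenta[c]furan-1,6-diol | OC1OC[C@]2(CC=C)CC[C@@](O)(C(C)C)[C@H]12 | intermediate
12 | bis(chloromagnesium) dialkoxide of 10: (1R,2R,5S)-2-(chloromagnesiooxy)-5-[(chloromagnesiooxy)methyl]-2-(propan-2-yl)-5-(prop-2-en-1-yl)cyclopentane-1-carbaldehyde | Cl[Mg]OC[C@]1(CC=C)CC[C@@](O[Mg]Cl)(C(C)C)[C@@H]1C=O | intermediate (not isolated)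
13 | (1R,2S,3S)-3-(hydroxymethyl)-2-[(1S)-1-hydroxy-3-methylbut-3-en-1-yl]-1-(propan-2-yl)-3-(prop-2-en-1-yl)cyclopentan-1-ol | OC[C@]1(CC=C)CC[C@@](O)(C(C)C)[C@@H]1[C@@H](O)CC(C)=C | intermediate
14 | (3R,3aS,4S,8aS)-8a-(hydroxymethyl)-6-methyl-3-(propan-2-yl)-1,2,3,3a,4,5,8,8a-octahydroazulene-3,4-diol | OC[C@]12CC[C@@](O)(C(C)C)[C@@H]1[C@@H](O)CC(C)=CC2 | intermediate
15 | O-{[(3R,3aS,4S,8aS)-3,4-dihydroxy-6-methyl-3-(propan-2-yl)-2,3,3a,4,5,8-hexahydroazulen-8a(1H)-yl]methyl} O-phenyl carbonothioate | S=C(Oc1ccccc1)OC[C@]12CC[C@@](O)(C(C)C)[C@@H]1[C@@H](O)CC(C)=CC2 | intermediate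
16 | (3R,3aS,4S,8aR)-6,8a-dimethyl-3-(propan-2-yl)-1,2,3,3a,4,5,8,8a-octahydroazulene-3,4-diol | C[C@]12CC[C@@](O)(C(C)C)[C@@H]1[C@@H](O)CC(C)=CC2 | intermediate
17 | (1R,4R,5S,6S,8R,9S)-8,9-epoxydaucane-4,6-diol | C[C@]12CC[C@@](O)(C(C)C)[C@@H]1[C@@H](O)C[C@@]3(C)O[C@H]3C2 | intermediate
18 | (1R,4R,5S,6S,8R,9S)-8,9-epoxy-4-hydroxydaucan-6-yl 4-methoxybenzoate | COc1ccc(C(=O)O[C@H]2C[C@@]3(C)O[C@H]3C[C@@]3(C)CC[C@@](O)(C(C)C)[C@H]23)cc1 | target

**Step count and risks**

Total step count: 12. Longest linear sequence: 11 steps (step 1 or step 2, then steps 3 to 12).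

Steps most likely to fail:

1. Step 6. What may go wrong: loss of water from the β-hydroxy aldehyde to the conjugated enal before the lactol closes, or reversal of the aldol addition. The fallback is a Lewis-acid Mukaiyama-type aldol cyclisation of an enol ether. It sets out from 9, which is dehydrated with MsCl and Et3N (CH2Cl2, 0 → 40 °C) to the cyclic enol ether 1-[(3S)-3-(prop-2-en-1-yl)-2,3-dihydrofuran-3-yl]-4-methylpentan-3-one F1. TiCl4 (CH2Cl2, −78 °C) then activates the ketone for attack by the enol ether carbon. That carbon is held in the furan ring, so only the cis-fused bicycle can form and no enolisable free aldehyde is present; the isopropyl group is again expected on the convex face. Aqueous NaHCO3 work-up should deliver the lactol, and the route is rejoined at 11.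

2. Step 7. What may go wrong: poor facial selectivity in the addition to the aldehyde if the magnesium chelate is not maintained, so that the C6 configuration is not controlled. The fallback sets out from 16 obtained with insufficient purity at C6. Oxidation with Dess–Martin periodinane (NaHCO3, CH2Cl2) converges the material on the β-hydroxy ketone (3R,3aR,8aR)-3-hydroxy-6,8a-dimethyl-3-(propan-2-yl)-2,3,3a,5,8,8a-hexahydroazulen-4(1H)-one F2. Hydroxyl-directed reduction with Me4NBH(OAc)3 (MeCN/AcOH, −20 °C) delivers hydride intramolecularly from the alkoxyborohydride on the β C4 oxygen to the β-face of the C6 carbonyl. This should give the 6α-alcohol, returning the route to 16.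

3. Step 10. What may go wrong: slow fragmentation of the primary C–O bond, so that the thionocarbonate is reduced back to the alcohol. The fallback sets out from 14. Chemoselective oxidation of the primary alcohol with TEMPO (cat.) and PhI(OAc)2 (1.1 equiv, CH2Cl2) should give the angular aldehyde (3R,3aS,4S,8aS)-3,4-dihydroxy-6-methyl-3-(propan-2-yl)-2,3,3a,4,5,8-hexahydroazulene-8a(1H)-carbaldehyde F3. This aldehyde has no α-hydrogen and should stay open, because the C6 hydroxyl lies on the face opposite the formyl group and closure on the C4 hydroxyl would need a strained bridged ring. Wolff–Kishner reduction (N2H4·H2O, KOH, diethylene glycol, 130 → 200 °C) proceeds through the hydrazone (3R,3aS,4S,8aS)-8a-(hydrazinylidenemethyl)-6-methyl-3-(propan-2-yl)-1,2,3,3a,4,5,8,8a-octahydroazulene-3,4-diol F4. It converts the formyl group into the C15 methyl group, rejoining the route at 16.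

**Further compounds**

F1 | step 6 | 1-[(3S)-3-(prop-2-en-1-yl)-2,3-dihydrofuran-3-yl]-4-methylpentan-3-one | C1=C[C@@](CC=C)(CCC(=O)C(C)C)CO1
F2 | step 7 | (3R,3aR,8aR)-3-hydroxy-6,8a-dimethyl-3-(propan-2-yl)-2,3,3a,5,8,8a-hexahydroazulen-4(1H)-one | C[C@]12CC[C@@](O)(C(C)C)[C@@H]1C(=O)CC(C)=CC2
F3 | step 10 | (3R,3aS,4S,8aS)-3,4-dihydroxy-6-methyl-3-(propan-2-yl)-2,3,3a,4,5,8-hexahydroazulene-8a(1H)-carbaldehyde | O=C[C@]12CC[C@@](O)(C(C)C)[C@@H]1[C@@H](O)CC(C)=CC2
F4 | step 10 | (3R,3aS,4S,8aS)-8a-(hydrazinylidenemethyl)-6-methyl-3-(propan-2-yl)-1,2,3,3a,4,5,8,8a-octahydroazulene-3,4-diol | NN=C[C@]12CC[C@@](O)(C(C)C)[C@@H]1[C@@H](O)CC(C)=CC2
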